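Assumption: (R)-(−)-linalool and (R)-α-hydroxy-γ-butyrolactone are bought at ≥98% ee; the product's ee cannot exceed theirs. The route is designed on paper and has not been run.

**Retrosynthetic overview**
- The quinone is unmasked last by Teuber oxidation of a 5-hydroxy-2H-chromene. The δ-lactone comes from a (Z)-enoate made by an Ando-type Horner–Wadsworth–Emmons reaction of a C7 aldehyde with an α-substituted diaryl phosphonate, whose stereocentre is bought as (R)-α-hydroxy-γ-butyrolactone.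
- Key step: the C7 aldehyde arises from a Johnson–Claisen [3,3]-sigmatropic rearrangement of an isopropenyl carbinol, which forms the C–C bond and the (E)-trisubstituted alkene of the linker.
- The carbinol comes from isomerisation of the prenyl epoxide of a linalool-derived chromene.
- The chromene comes from ring-closing metathesis of a styrene/vinyl pair, set up by SNAr of (R)-linalool alkoxide on an ortho-fluorobenzaldehyde. The linalool C–O bond is never broken, so C2 is bought.
- Ring order: pyran ring of the chromene first (metathesis), δ-lactone second (acid lactonisation), quinone oxidation state last.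

**Route**

Step 1
Reactants: 1 5-fluoro-2-methylphenol
Product: 2 4-fluoro-2-(methoxymethoxy)-1-methylbenzene
Conditions: MOMCl, i-Pr2NEt, CH2Cl2, 0 °C → rt
Reagents that add atoms: chloromethyl methyl ether (MOMCl), COCCl
Why: Base-mediated O-alkylation (MOM protection) masks the phenol as an acetal that survives all later basic and organometallic steps and directs the next lithiation.

Step 2
Reactants: 2 4-fluoro-2-(methoxymethoxy)-1-methylbenzene
Product: 4 6-fluoro-2-(methoxymethoxy)-3-methylbenzaldehyde, via aryllithium 3 (not isolated)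
Conditions: n-BuLi, THF, −78 °C; then DMF, −78 → 0 °C; H2O
Reagents that add atoms: N,N-dimethylformamide, CN(C)C=O
Why: Directed ortho-metalation lithiates the only ring position flanked by both OMOM and F (at −78 °C, too cold for LiF loss to an aryne), and DMF formylates the aryllithium.

Step 3
Reactants: 4 6-fluoro-2-(methoxymethoxy)-3-methylbenzaldehyde; 5 (R)-(−)-linalool
Product: 7 6-{[(3R)-3,7-dimethylocta-1,6-dien-3-yl]oxy}-2-(methoxymethoxy)-3-methylbenzaldehyde, via potassium (R)-linaloolate 6 (not isolated)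
Conditions: 5, KN(SiMe3)2, THF, 0 °C; then 4, DMF, 0 °C → rt (≤45 °C)
Reagents that add atoms: none
Why: SNAr (addition–elimination) of the tertiary alkoxide on the ortho-formyl-activated aryl fluoride; the alkoxide has no α-hydrogen to reduce the aldehyde, and because the linalool C–O bond is never broken the bought (R) centre becomes the future C2 unchanged.

Step 4
Reactants: 7 6-{[(3R)-3,7-dimethylocta-1,6-dien-3-yl]oxy}-2-(methoxymethoxy)-3-methylbenzaldehyde
Product: 8 1-{[(3R)-3,7-dimethylocta-1,6-dien-3-yl]oxy}-2-ethenyl-3-(methoxymethoxy)-4-methylbenzene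
Conditions: Ph3PCH3Br, KOt-Bu, THF, 0 °C → rt
Reagents that add atoms: methyltriphenylphosphonium bromide, C[P+](c1ccccc1)(c1ccccc1)c1ccccc1.[Br-]
Why: Wittig methylenation with the small unstabilised ylide turns the hindered aldehyde into the styrene needed for ring closure without touching the stereocentre.

Step 5
Reactants: 8 1-{[(3R)-3,7-dimethylocta-1,6-dien-3-yl]oxy}-2-ethenyl-3-(methoxymethoxy)-4-methylbenzene
Product: 9 2-[(3R)-3-{[2-ethenyl-3-(methoxymethoxy)-4-methylphenyl]oxy}-3-methylpent-4-en-1-yl]-3,3-dimethyloxirane (1:1 epimers at the oxirane CH)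
Conditions: mCPBA (1.05 equiv), CH2Cl2, 0 °C
Reagents that add atoms: 3-chloroperoxybenzoic acid (mCPBA), OOC(=O)c1cccc(Cl)c1
Why: Prilezhaev epoxidation is chemoselective for the electron-rich trisubstituted alkene over the two monosubstituted ones, which masks it during metathesis and prepares the allylic alcohol; the new oxirane centre forms unselectively and is erased in step 8.

Step 6
Reactants: 9 2-[(3R)-3-{[2-ethenyl-3-(methoxymethoxy)-4-methylphenyl]oxy}-3-methylpent-4-en-1-yl]-3,3-dimethyloxirane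
Product: 10 (2R)-2-[2-(3,3-dimethyloxiran-2-yl)ethyl]-5-(methoxymethoxy)-2,6-dimethyl-2H-chromene
Conditions: second-generation Grubbs catalyst (H2IMes)(PCy3)Cl2Ru=CHPh (5 mol%), CH2Cl2, 40 °C
Reagents that add atoms: none
Why: Ring-closing metathesis of the styrene with the hindered vinyl group closes the pyran ring with loss of ethene at 40 °C (below the onset of aromatic Claisen rearrangement of the aryl tert-allyl ether) and leaves the quaternary C–O centre untouched.

Step 7
Reactants: 10 (2R)-2-[2-(3,3-dimethyloxiran-2-yl)ethyl]-5-(methoxymethoxy)-2,6-dimethyl-2H-chromene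
Product: 11 5-[(2R)-5-(methoxymethoxy)-2,6-dimethyl-2H-chromen-2-yl]-2-methylpent-1-en-3-ol (1:1 carbinol epimers)
Conditions: Et2AlCl, lithium 2,2,6,6-tetramethylpiperidide (from the amine and n-BuLi), PhMe, 0 °C; aq. KNaC4H4O6
Reagents that add atoms: none
Why: Yamamoto–Nozaki epoxide-to-allylic-alcohol isomerisation: the bulky aluminium amide binds the oxirane oxygen and removes a methyl proton syn to it, opening the tertiary C–O bond to the isopropenyl carbinol (both carbinol epimers are used).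

Step 8 (key step)
Reactants: 11 5-[(2R)-5-(methoxymethoxy)-2,6-dimethyl-2H-chromen-2-yl]-2-methylpent-1-en-3-ol
Product: 13 ethyl (4E)-7-[(2R)-5-(methoxymethoxy)-2,6-dimethyl-2H-chromen-2-yl]-4-methylhept-4-enoate, via ketene acetal 12 (not isolated)
Conditions: MeC(OEt)3 (8 equiv), EtCO2H (10 mol%), PhMe, 110 °C, EtOH distilled off
Reagents that add atoms: triethyl orthoacetate, CC(OCC)(OCC)OCC
Why: Johnson–Claisen [3,3]-sigmatropic rearrangement of the in-situ ketene acetal through a chair transition state with the chain equatorial (an axial chain clashes 1,3-diaxially with OEt) forms the new C–C bond and the (E)-trisubstituted alkene (expected ≥95:5) and converts both carbinol epimers into one product; 110 °C is the ceiling chosen to spare the chromene.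

Step 9
Reactants: 13 ethyl (4E)-7-[(2R)-5-(methoxymethoxy)-2,6-dimethyl-2H-chromen-2-yl]-4-methylhept-4-enoate
Product: 14 (4E)-7-[(2R)-5-(methoxymethoxy)-2,6-dimethyl-2H-chromen-2-yl]-4-methylhept-4-enal
Conditions: i-Bu2AlH (1.05 equiv), CH2Cl2, −78 °C; aq. KNaC4H4O6
Reagents that add atoms: none
Why: Partial ester reduction: at −78 °C the tetrahedral aluminium hemiacetal is stable and releases the aldehyde only on work-up.

Step 10
Reactants: 15 (R)-α-hydroxy-γ-butyrolactone
Product: 16 (3R)-4-methylpentane-1,3,4-triol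
Conditions: MeMgBr (3.5 equiv), THF, 0 °C → rt; aq. NH4Cl
Reagents that add atoms: methylmagnesium bromide, C[Mg]Br
Why: Double Grignard addition to the lactone carbonyl (after deprotonation of the OH) gives the tertiary carbinol; the bought stereocentre is not involved and stays (R).

Step 11
Reactants: 16 (3R)-4-methylpentane-1,3,4-triol
Product: 17 2-[(4R)-2,2,5,5-tetramethyl-1,3-dioxolan-4-yl]ethan-1-ol
Conditions: Me2C(OMe)2, TsOH (cat.), acetone, rt
Reagents that add atoms: 2,2-dimethoxypropane, COC(C)(C)OC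
Why: Acid-catalysed acetalisation under equilibrating conditions gives the five-membered dioxolane of the vicinal diol (favoured over the six-membered 1,3-acetonide), leaving the primary OH free.

Step 12
Reactants: 17 2-[(4R)-2,2,5,5-tetramethyl-1,3-dioxolan-4-yl]ethan-1-ol
Product: 18 (4R)-4-(2-iodoethyl)-2,2,5,5-tetramethyl-1,3-dioxolane
Conditions: I2, PPh3, imidazole, CH2Cl2, 0 °C → rt
Reagents that add atoms: iodine, II
Why: Appel-type (Garegg–Samuelsson) iodination replaces the primary OH by SN2 at CH2, remote from the stereocentre.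

Step 13
Reactants: 18 (4R)-4-(2-iodoethyl)-2,2,5,5-tetramethyl-1,3-dioxolane; 19 ethyl 2-[bis(2-methylphenoxy)phosphoryl]acetate
Product: 21 ethyl 2-[bis(2-methylphenoxy)phosphoryl]-4-[(4R)-2,2,5,5-tetramethyl-1,3-dioxolan-4-yl]butanoate (epimers at C2), via sodium enolate 20 (not isolated)
Conditions: 19, NaH, DMF, 0 °C; then 18, 50 °C
Reagents that add atoms: none
Why: SN2 C-alkylation of the stabilised phosphonoacetate anion by the unhindered primary iodide; the new α-centre is a mixture but becomes sp2 in step 14.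

Step 14
Reactants: 14 (4E)-7-[(2R)-5-(methoxymethoxy)-2,6-dimethyl-2H-chromen-2-yl]-4-methylhept-4-enal; 21 ethyl 2-[bis(2-methylphenoxy)phosphoryl]-4-[(4R)-2,2,5,5-tetramethyl-1,3-dioxolan-4-yl]butanoate
Product: 23 ethyl (2Z,6E)-9-[(2R)-5-(methoxymethoxy)-2,6-dimethyl-2H-chromen-2-yl]-6-methyl-2-{2-[(4R)-2,2,5,5-tetramethyl-1,3-dioxolan-4-yl]ethyl}nona-2,6-dienoate, via sodium phosphonate enolate 22 (not isolated)
Conditions: 21, NaH, THF, 0 °C; then 14, −78 → 0 °C
Reagents that add atoms: none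
Why: Ando variant of the Horner–Wadsworth–Emmons olefination: the electron-poor diaryl phosphonate makes the syn-oxaphosphetane collapse irreversibly, giving the (Z)-enoate with the chain cis to the ester (expected ≥93:7; minor (E)-isomer removed by chromatography).

Step 15
Reactants: 23 ethyl (2Z,6E)-9-[(2R)-5-(methoxymethoxy)-2,6-dimethyl-2H-chromen-2-yl]-6-methyl-2-{2-[(4R)-2,2,5,5-tetramethyl-1,3-dioxolan-4-yl]ethyl}nona-2,6-dienoate
Product: 25 (3Z,6R)-3-{(4E)-7-[(2R)-5-hydroxy-2,6-dimethyl-2H-chromen-2-yl]-4-methylhept-4-en-1-ylidene}-6-(2-hydroxypropan-2-yl)oxan-2-one, via dihydroxy ester 24 (not isolated)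
Conditions: aq. HCl (1 M), THF, 40 °C; then TsOH (cat.), PhMe, 40 °C
Reagents that add atoms: none
Why: Acid hydrolysis removes the acetonide and the MOM acetal, and the freed secondary δ-hydroxyl closes the six-membered lactone by transesterification (favoured over seven-membered closure by the tertiary OH); the C6–O bond is not broken so C6 stays (R), and the mild acid does not isomerise the (Z)-alkene.

Step 16
Reactants: 25 (3Z,6R)-3-{(4E)-7-[(2R)-5-hydroxy-2,6-dimethyl-2H-chromen-2-yl]-4-methylhept-4-en-1-ylidene}-6-(2-hydroxypropan-2-yl)oxan-2-one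
Product: 26 (2R)-2-{(3E)-7-[(3Z,6R)-6-(2-hydroxypropan-2-yl)-2-oxooxan-3-ylidene]-4-methylhept-3-en-1-yl}-2,6-dimethyl-2H-chromene-5,8-dione (CNP0134417.1)
Conditions: ON(SO3K)2 (2.5 equiv), KH2PO4 (aq), acetone, 0 °C → rt
Reagents that add atoms: potassium nitrosodisulfonate, [O]N(S(=O)(=O)[O-])S(=O)(=O)[O-].[K+].[K+]
Why: Teuber oxidation: the nitroxyl radical oxidises the phenol, whose para position (C8) is free, to the para-quinone and delivers the C8 oxygen, while alkenes, lactone and tertiary alcohol are inert.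

**Compound list**
1 | 5-fluoro-2-methylphenol | Cc1ccc(F)cc1O | starting material
2 | 4-fluoro-2-(methoxymethoxy)-1-methylbenzene | Cc1ccc(F)cc1OCOC | intermediate
3 | [6-fluoro-2-(methoxymethoxy)-3-methylphenyl]lithium | Cc1ccc(F)c([Li])c1OCOC | intermediate (not isolated)
4 | 6-fluoro-2-(methoxymethoxy)-3-methylbenzaldehyde | Cc1ccc(F)c(C=O)c1OCOC | intermediate
5 | (R)-(−)-linalool, (3R)-3,7-dimethylocta-1,6-dien-3-ol | C=C[C@](C)(O)CCC=C(C)C | starting material
6 | potassium (3R)-3,7-dimethylocta-1,6-dien-3-olate | C=C[C@](C)([O-])CCC=C(C)C.[K+] | intermediate (not isolated)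
7 | 6-{[(3R)-3,7-dimethylocta-1,6-dien-3-yl]oxy}-2-(methoxymethoxy)-3-methylbenzaldehyde | C=C[C@](C)(Oc1ccc(C)c(OCOC)c1C=O)CCC=C(C)C | intermediate
8 | 1-{[(3R)-3,7-dimethylocta-1,6-dien-3-yl]oxy}-2-ethenyl-3-(methoxymethoxy)-4-methylbenzene | C=C[C@](C)(Oc1ccc(C)c(OCOC)c1C=C)CCC=C(C)C | intermediate
9 | 2-[(3R)-3-{[2-ethenyl-3-(methoxymethoxy)-4-methylphenyl]oxy}-3-methylpent-4-en-1-yl]-3,3-dimethyloxirane (epimers at oxirane CH) | C=C[C@](C)(Oc1ccc(C)c(OCOC)c1C=C)CCC1OC1(C)C | intermediate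
10 | (2R)-2-[2-(3,3-dimethyloxiran-2-yl)ethyl]-5-(methoxymethoxy)-2,6-dimethyl-2H-chromene | C[C@@]1(CCC2OC2(C)C)C=Cc2c(OCOC)c(C)ccc2O1 | intermediate
11 | 5-[(2R)-5-(methoxymethoxy)-2,6-dimethyl-2H-chromen-2-yl]-2-methylpent-1-en-3-ol (carbinol epimers) | C[C@@]1(CCC(O)C(C)=C)C=Cc2c(OCOC)c(C)ccc2O1 | intermediate
12 | (2R)-2-{3-[(1-ethoxyethenyl)oxy]-4-methylpent-4-en-1-yl}-5-(methoxymethoxy)-2,6-dimethyl-2H-chromene (ketene acetal) | C[C@@]1(CCC(OC(=C)OCC)C(C)=C)C=Cc2c(OCOC)c(C)ccc2O1 | intermediate (not isolated)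
13 | ethyl (4E)-7-[(2R)-5-(methoxymethoxy)-2,6-dimethyl-2H-chromen-2-yl]-4-methylhept-4-enoate | C[C@@]1(CC/C=C(\C)CCC(=O)OCC)C=Cc2c(OCOC)c(C)ccc2O1 | intermediate
14 | (4E)-7-[(2R)-5-(methoxymethoxy)-2,6-dimethyl-2H-chromen-2-yl]-4-methylhept-4-enal | C[C@@]1(CC/C=C(\C)CCC=O)C=Cc2c(OCOC)c(C)ccc2O1 | intermediate
15 | (R)-α-hydroxy-γ-butyrolactone, (3R)-3-hydroxyoxolan-2-one | O[C@@H]1CCOC1=O | starting material
16 | (3R)-4-methylpentane-1,3,4-triol | OCC[C@@H](O)C(C)(C)O | intermediate
17 | 2-[(4R)-2,2,5,5-tetramethyl-1,3-dioxolan-4-yl]ethan-1-ol | OCC[C@H]1OC(C)(C)OC1(C)C | intermediate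
18 | (4R)-4-(2-iodoethyl)-2,2,5,5-tetramethyl-1,3-dioxolane | ICC[C@H]1OC(C)(C)OC1(C)C | intermediate
19 | ethyl 2-[bis(2-methylphenoxy)phosphoryl]acetate | CCOC(=O)CP(=O)(Oc1ccccc1C)Oc1ccccc1C | starting material
20 | sodium enolate of 19 | CCOC(=O)[CH-]P(=O)(Oc1ccccc1C)Oc1ccccc1C.[Na+] | intermediate (not isolated)
21 | ethyl 2-[bis(2-methylphenoxy)phosphoryl]-4-[(4R)-2,2,5,5-tetramethyl-1,3-dioxolan-4-yl]butanoate (epimers at C2) | CCOC(=O)C(CC[C@H]1OC(C)(C)OC1(C)C)P(=O)(Oc1ccccc1C)Oc1ccccc1C | intermediate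
22 | sodium enolate of 21 | CCOC(=O)[C-](CC[C@H]1OC(C)(C)OC1(C)C)P(=O)(Oc1ccccc1C)Oc1ccccc1C.[Na+] | intermediate (not isolated)
23 | ethyl (2Z,6E)-9-[(2R)-5-(methoxymethoxy)-2,6-dimethyl-2H-chromen-2-yl]-6-methyl-2-{2-[(4R)-2,2,5,5-tetramethyl-1,3-dioxolan-4-yl]ethyl}nona-2,6-dienoate | C[C@@]1(CC/C=C(\C)CC/C=C(/CC[C@H]3OC(C)(C)OC3(C)C)C(=O)OCC)C=Cc2c(OCOC)c(C)ccc2O1 | intermediate
24 | ethyl (2Z,6E)-2-[(3R)-3,4-dihydroxy-4-methylpentyl]-9-[(2R)-5-hydroxy-2,6-dimethyl-2H-chromen-2-yl]-6-methylnona-2,6-dienoate | C[C@@]1(CC/C=C(\C)CC/C=C(/CC[C@@H](O)C(C)(C)O)C(=O)OCC)C=Cc2c(O)c(C)ccc2O1 | intermediate (not isolated)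
25 | (3Z,6R)-3-{(4E)-7-[(2R)-5-hydroxy-2,6-dimethyl-2H-chromen-2-yl]-4-methylhept-4-en-1-ylidene}-6-(2-hydroxypropan-2-yl)oxan-2-one | C[C@@]1(CC/C=C(\C)CC/C=C3/CC[C@H](C(C)(C)O)OC3=O)C=Cc2c(O)c(C)ccc2O1 | intermediate
26 | (2R)-2-{(3E)-7-[(3Z,6R)-6-(2-hydroxypropan-2-yl)-2-oxooxan-3-ylidene]-4-methylhept-3-en-1-yl}-2,6-dimethyl-2H-chromene-5,8-dione | CC1=CC(=O)C2=C(C=C[C@@](C)(CC/C=C(\C)CC/C=C3/CC[C@H](C(C)(C)O)OC3=O)O2)C1=O | target

**Totals**
Total steps: 16. Longest linear sequence: 12 (steps 1–9, then 14–16); the phosphonate branch is steps 10–13.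

**Three steps most likely to fail, with fallbacks**

Step 3 (SNAr of a hindered tertiary alkoxide on a fluoride activated only by an ortho-formyl group). The fallback changes the electrophile to a nitrile, which activates more strongly, is smaller, and is not consumed by alkoxide addition. It sets out from 4: oxidative amination with I2 and aqueous NH3 in THF gives 6-fluoro-2-(methoxymethoxy)-3-methylbenzonitrile F1. SNAr with potassium (R)-linaloolate 6 in THF/DMF at rt gives 6-{[(3R)-3,7-dimethylocta-1,6-dien-3-yl]oxy}-2-(methoxymethoxy)-3-methylbenzonitrile F2. Reduction with i-Bu2AlH in PhMe at −78 °C and buffered aqueous work-up returns to the route at 7.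

Step 8 (the Claisen step exposes the chiral 2H-chromene to 110 °C, where slow retro-6π ring opening could erode C2, and needs high E-selectivity). The fallback is an enolate Claisen at or below room temperature. It sets out from 11: Ac2O, pyridine and DMAP give 5-[(2R)-5-(methoxymethoxy)-2,6-dimethyl-2H-chromen-2-yl]-2-methylpent-1-en-3-yl acetate F3. LiN(i-Pr)2 and Me3SiCl in THF at −78 °C give the trimethylsilyl ketene acetal F4, which undergoes the Ireland–Claisen rearrangement on warming to rt. Aqueous work-up gives (4E)-7-[(2R)-5-(methoxymethoxy)-2,6-dimethyl-2H-chromen-2-yl]-4-methylhept-4-enoic acid F5. Esterification with EtI and K2CO3 in DMF returns to the route at 13.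

Step 14 (Z-selectivity and reactivity of the α-branched diaryl phosphonate; this fallback also bypasses the alkylation of step 13). The fallback builds the trisubstituted alkene by stereodefined cross-coupling instead of olefination. It sets out from 14: CBr4, PPh3 and Et3N in CH2Cl2 at 0 °C give (2R)-2-[(3E)-8,8-dibromo-4-methylocta-3,7-dien-1-yl]-5-(methoxymethoxy)-2,6-dimethyl-2H-chromene F6. Iodide 18 with Zn dust and LiCl in THF gives {2-[(4R)-2,2,5,5-tetramethyl-1,3-dioxolan-4-yl]ethyl}zinc iodide F7. Trans-selective Negishi mono-alkylation of F6 with F7, catalysed by PdCl2(DPEphos), replaces the bromine trans to the chain and gives (2R)-2-{(3E,7Z)-8-bromo-4-methyl-10-[(4R)-2,2,5,5-tetramethyl-1,3-dioxolan-4-yl]deca-3,7-dien-1-yl}-5-(methoxymethoxy)-2,6-dimethyl-2H-chromene F8. Stereoretentive ethoxycarbonylation (CO 1 atm, EtOH, Et3N, Pd(PPh3)4, DMF, 70 °C) returns to the route at 23.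

**Further compounds**
F1 | step 3 | 6-fluoro-2-(methoxymethoxy)-3-methylbenzonitrile | Cc1ccc(F)c(C#N)c1OCOC
F2 | step 3 | 6-{[(3R)-3,7-dimethylocta-1,6-dien-3-yl]oxy}-2-(methoxymethoxy)-3-methylbenzonitrile | C=C[C@](C)(Oc1ccc(C)c(OCOC)c1C#N)CCC=C(C)C
F3 | step 8 | 5-[(2R)-5-(methoxymethoxy)-2,6-dimethyl-2H-chromen-2-yl]-2-methylpent-1-en-3-yl acetate | C[C@@]1(CCC(OC(C)=O)C(C)=C)C=Cc2c(OCOC)c(C)ccc2O1
F4 | step 8 | (2R)-5-(methoxymethoxy)-2,6-dimethyl-2-[4-methyl-3-({1-[(trimethylsilyl)oxy]ethenyl}oxy)pent-4-en-1-yl]-2H-chromene | C[C@@]1(CCC(OC(=C)O[Si](C)(C)C)C(C)=C)C=Cc2c(OCOC)c(C)ccc2O1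
F5 | step 8 | (4E)-7-[(2R)-5-(methoxymethoxy)-2,6-dimethyl-2H-chromen-2-yl]-4-methylhept-4-enoic acid | C[C@@]1(CC/C=C(\C)CCC(O)=O)C=Cc2c(OCOC)c(C)ccc2O1
F6 | step 14 | (2R)-2-[(3E)-8,8-dibromo-4-methylocta-3,7-dien-1-yl]-5-(methoxymethoxy)-2,6-dimethyl-2H-chromene | C[C@@]1(CC/C=C(\C)CCC=C(Br)Br)C=Cc2c(OCOC)c(C)ccc2O1
F7 | step 14 | {2-[(4R)-2,2,5,5-tetramethyl-1,3-dioxolan-4-yl]ethyl}zinc iodide | I[Zn]CC[C@H]1OC(C)(C)OC1(C)C
F8 | step 14 | (2R)-2-{(3E,7Z)-8-bromo-4-methyl-10-[(4R)-2,2,5,5-tetramethyl-1,3-dioxolan-4-yl]deca-3,7-dien-1-yl}-5-(methoxymethoxy)-2,6-dimethyl-2H-chromene | C[C@@]1(CC/C=C(\C)CC/C=C(Br)/CC[C@H]3OC(C)(C)OC3(C)C)C=Cc2c(OCOC)c(C)ccc2O1
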